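The target is cut at the two bonds that flank C3 of the ring B dihydrofuran: C3 to the ring B arene carbon C3a, and the exocyclic CH2 to C2 of benzofuran ring C. That aryl–CH–CH2–heteroaryl array is the two-carbon unit of a vinylboronate, so a single conjunctive cross-coupling unites a ring B aryllithium, vinylboronic ester and a ring C benzofuran-2-yl triflate, sets the C3 configuration through the catalyst and leaves boron on C3, where the spiro carbon must go. The three isovaleryl groups travel as silyl enol ethers; ring A and the spiro carbon are then added by stereoretentive boronate homologation, before acid spiroketalization and hydrogenolysis.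

Key step: step 17

Assumption: the (Sp,Sp) antipode of MandyPhos is taken to give the R boronate when an aryl group migrates, so the (Rp,Rp) antipode is specified for the S boronate 31; the sense is to be checked on the first run (chiral HPLC of the derived carbinol) and the ligand antipode exchanged if needed.
Remark: the S boronate 31 maps onto C3 (S) of the target under retention; the silyl enol ethers are drawn Z, and either geometry hydrolyses to the same ketone.
Abbreviations: Ar = 6-(benzyloxy)-2,4-bis(methoxymethoxy)-3-[(Z)-3-methyl-1-(triisopropylsilyloxy)but-1-enyl]phenyl (protected ring A or ring B unit); Bf = 4,6-bis(benzyloxy)-5-[(Z)-3-methyl-1-(triisopropylsilyloxy)but-1-enyl]benzofuran-2-yl (protected ring C unit); MOM = methoxymethyl; TIPS = triisopropylsilyl; Cb = N,N-diisopropylcarbamoyl; pin = pinacolato; DMP = Dess–Martin periodinane; NIS = N-iodosuccinimide.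

Step 1
Reactants: 1 phloroglucinol; 2 isovaleryl chloride
Product: 3 1-(2,4,6-trihydroxyphenyl)-3-methylbutan-1-one
Conditions: AlCl3, PhNO2/CH2Cl2, 0 → 45 °C
Reagents that add atoms: isovaleryl chloride, CC(C)CC(Cl)=O
Why: Friedel–Crafts acylation of the triply activated ring should stop after one acyl group because the chelated ketone deactivates the arene.

Step 2
Reactants: 3 1-(2,4,6-trihydroxyphenyl)-3-methylbutan-1-one; 4 benzyl bromide
Product: 5 1-[4-(benzyloxy)-2,6-dihydroxyphenyl]-3-methylbutan-1-one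
Conditions: BnBr (1.0 equiv), K2CO3 (1.0 equiv), acetone, rt → 40 °C
Reagents that add atoms: benzyl bromide, BrCc1ccccc1
Why: Williamson etherification should take the 4-hydroxyl, which is the most acidic and the only one not hydrogen-bonded to the ketone.

Step 3
Reactants: 5 1-[4-(benzyloxy)-2,6-dihydroxyphenyl]-3-methylbutan-1-one; 6 chloromethyl methyl ether
Product: 7 1-[4-(benzyloxy)-2,6-bis(methoxymethoxy)phenyl]-3-methylbutan-1-one
Conditions: NaH, MOMCl, DMF, 0 °C → rt
Reagents that add atoms: chloromethyl methyl ether, COCCl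
Why: O-alkylation of both sodium phenoxides by the reactive α-chloro ether (acetal-type Williamson etherification) should protect the two chelated hydroxyls, which later become the ring oxygen and the acyl-bonded hydroxyl.

Step 4
Reactants: 7 1-[4-(benzyloxy)-2,6-bis(methoxymethoxy)phenyl]-3-methylbutan-1-one
Product: 9 {[(Z)-1-[4-(benzyloxy)-2,6-bis(methoxymethoxy)phenyl]-3-methylbut-1-enyl]oxy}triisopropylsilane, via potassium enolate 8 (not isolated)
Conditions: KN(SiMe3)2, THF, −78 °C; then TIPSOTf, −78 → 0 °C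
Reagents that add atoms: triisopropylsilyl trifluoromethanesulfonate, CC(C)[Si](C(C)C)(C(C)C)OS(=O)(=O)C(F)(F)F
Why: Kinetic enolization at the only α-methylene and O-silylation (silyl enol ether formation) should mask the ketone for the organolithium steps, the low temperature sparing the MOM acetals.

Step 5
Reactants: 7 1-[4-(benzyloxy)-2,6-bis(methoxymethoxy)phenyl]-3-methylbutan-1-one
Product: 10 1-[4-(benzyloxy)-3-iodo-2,6-bis(methoxymethoxy)phenyl]-3-methylbutan-1-one
Conditions: NIS (1.05 equiv), MeCN, 0 °C → rt, dark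
Reagents that add atoms: N-iodosuccinimide, O=C1CCC(=O)N1I
Why: Electrophilic aromatic iodination should take one of the two equivalent ring positions, each ortho to OMOM and OBn, para to the second OMOM and meta to the acyl group, and the acid-free conditions and the single equivalent of reagent should spare the acetals and hold the reaction at the monoiodide.

Step 6
Reactants: 10 1-[4-(benzyloxy)-3-iodo-2,6-bis(methoxymethoxy)phenyl]-3-methylbutan-1-one
Product: 12 Ar iodide, {[(Z)-1-[4-(benzyloxy)-3-iodo-2,6-bis(methoxymethoxy)phenyl]-3-methylbut-1-enyl]oxy}triisopropylsilane, via potassium enolate 11 (not isolated)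
Conditions: KN(SiMe3)2, THF, −78 °C; then TIPSOTf, −78 → 0 °C
Reagents that add atoms: triisopropylsilyl trifluoromethanesulfonate, CC(C)[Si](C(C)C)(C(C)C)OS(=O)(=O)C(F)(F)F
Why: The same kinetic enolization and O-silylation as in step 4 (silyl enol ether formation) should mask the ketone before the aryl–metal bond is made, the aryl iodide having no ortho hydrogen through which an amide base could form an aryne.

Step 7
Reactants: 12 Ar iodide; 13 ethylene oxide
Product: 15 2-Ar-ethanol, via arylmagnesium chloride 14 (not isolated)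
Conditions: i-PrMgCl·LiCl (1.1 equiv), THF, 0 °C → rt; then CuI (10 mol%), ethylene oxide (3 equiv), −30 → 0 °C
Reagents that add atoms: ethylene oxide, C1CO1
Why: Iodine–magnesium exchange, assisted by the two ortho alkoxy groups, should give arylmagnesium 14, and its copper-catalysed epoxide opening then installs the two carbons that become the ring A methylene and the spiro carbon without a Lewis acid that would threaten the MOM acetals and the silyl enol ether.

Step 8
Reactants: 15 2-Ar-ethanol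
Product: 16 2-Ar-acetaldehyde
Conditions: DMP, NaHCO3, CH2Cl2, 0 °C → rt
Reagents that add atoms: none
Why: Buffered Dess–Martin oxidation should give the arylacetaldehyde without touching the acetals or the silyl enol ether.

Step 9
Reactants: 16 2-Ar-acetaldehyde
Product: 18 2-Ar-1-(tributylstannyl)ethyl N,N-diisopropylcarbamate (racemic), via stannyl alkoxide 17 (not isolated)
Conditions: Bu3SnH, LiN(iPr)2, THF, 0 °C; 16, −78 °C; then iPr2NC(O)Cl, −78 °C → rt
Reagents that add atoms: tributyltin hydride, CCCC[SnH](CCCC)CCCC; N,N-diisopropylcarbamoyl chloride, CC(C)N(C(C)C)C(Cl)=O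
Why: 1,2-Addition of Bu3SnLi to the aldehyde and in situ O-carbamoylation (α-alkoxystannane synthesis) should store the future carbenoid so that it is later released by tin–lithium exchange instead of a deprotonation that would compete with ortho-metalation of the ring.

Step 10
Reactants: 3 1-(2,4,6-trihydroxyphenyl)-3-methylbutan-1-one; 19 allyl bromide
Product: 20 1-[4-(allyloxy)-2,6-dihydroxyphenyl]-3-methylbutan-1-one
Conditions: allyl bromide (1.0 equiv), K2CO3 (1.0 equiv), acetone, rt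
Reagents that add atoms: allyl bromide, C=CCBr
Why: Williamson etherification should again select the acidic, non-chelated 4-hydroxyl, the oxygen that becomes O1 of benzofuran ring C.

Step 11
Reactants: 20 1-[4-(allyloxy)-2,6-dihydroxyphenyl]-3-methylbutan-1-one; 4 benzyl bromide
Product: 21 1-[4-(allyloxy)-2,6-bis(benzyloxy)phenyl]-3-methylbutan-1-one
Conditions: BnBr, K2CO3, Bu4NI (cat.), DMF, 70 °C
Reagents that add atoms: benzyl bromide, BrCc1ccccc1
Why: Forcing Williamson etherification should benzylate both chelated hydroxyls.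

Step 12
Reactants: 21 1-[4-(allyloxy)-2,6-bis(benzyloxy)phenyl]-3-methylbutan-1-one
Product: 22 1-[3-allyl-2,6-bis(benzyloxy)-4-hydroxyphenyl]-3-methylbutan-1-one
Conditions: PhNEt2, 195 °C
Reagents that add atoms: none
Why: Aromatic Claisen rearrangement should move the allyl group to either of the two equivalent ortho positions and free the phenol next to it.

Step 13
Reactants: 22 1-[3-allyl-2,6-bis(benzyloxy)-4-hydroxyphenyl]-3-methylbutan-1-one
Product: 24 1-[4,6-bis(benzyloxy)-2-hydroxy-2,3-dihydrobenzofuran-5-yl]-3-methylbutan-1-one (racemic lactol), via arylacetaldehyde 23 (not isolated)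
Conditions: OsO4 (cat.), NaIO4, 2,6-lutidine, dioxane/H2O, rt
Reagents that add atoms: sodium periodate, [Na+].[O-]I(=O)(=O)=O (oxygen source, relayed by OsO4)
Why: Lemieux–Johnson cleavage of the terminal alkene should give the arylacetaldehyde, which closes on the adjacent phenol to the five-membered lactol.

Step 14
Reactants: 24 lactol
Product: 25 4,6-bis(benzyloxy)-5-(3-methylbutanoyl)benzofuran-2(3H)-one
Conditions: TEMPO (cat.), PhI(OAc)2, CH2Cl2, rt
Reagents that add atoms: none
Why: Oxoammonium-mediated oxidation of the lactol to the lactone is near neutral and should avoid acid-induced dehydration to the benzofuran.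

Step 15
Reactants: 25 benzofuran-2(3H)-one
Product: 26 4,6-bis(benzyloxy)-5-(3-methylbutanoyl)benzofuran-2-yl trifluoromethanesulfonate
Conditions: Tf2O, iPr2NEt, CH2Cl2, −78 → 0 °C
Reagents that add atoms: trifluoromethanesulfonic anhydride, O=S(=O)(OS(=O)(=O)C(F)(F)F)C(F)(F)F
Why: The lactone enolizes far more readily than the hindered ketone, and O-sulfonylation of the aromatic 2-oxidobenzofuran (enol triflate formation) should give the heteroaryl triflate.

Step 16
Reactants: 26 benzofuran-2-yl triflate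
Product: 27 Bf trifluoromethanesulfonate (4,6-bis(benzyloxy)-5-[(Z)-3-methyl-1-(triisopropylsilyloxy)but-1-enyl]benzofuran-2-yl trifluoromethanesulfonate)
Conditions: TIPSOTf, iPr2NEt, CH2Cl2, 0 °C → rt
Reagents that add atoms: triisopropylsilyl trifluoromethanesulfonate, CC(C)[Si](C(C)C)(C(C)C)OS(=O)(=O)C(F)(F)F
Why: Silyl triflate and amine base convert the ketone into its silyl enol ether (soft enolization), so that ring C carries no carbonyl group into the two organometallic steps that follow.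

Step 17
Reactants: 9 common arene; 28 vinylboronic acid pinacol ester; 27 Bf trifluoromethanesulfonate
Product: 31 2-[(1S)-1-Ar-2-Bf-ethyl]-4,4,5,5-tetramethyl-1,3,2-dioxaborolane, via aryllithium 29 (not isolated), via ate complex 30 (not isolated)
Conditions: 9 (1.2 equiv), n-BuLi (1.15 equiv), THF, −20 → 0 °C; 28 (1.15 equiv), −78 °C → rt; then 27 (1.0 equiv), Pd(OAc)2 (3 mol%), (Rp,Rp)-MandyPhos (3.6 mol%), THF, 60 °C
Reagents that add atoms: none
Why: Directed ortho-metalation of 9 at one of its two equivalent positions between OMOM and OBn gives aryllithium 29, which adds to boron of 28 to give the four-coordinate ate complex 30; zerovalent palladium formed from Pd(OAc)2 and the bisphosphine inserts into the C2–O bond of 27, and the resulting cationic benzofuranyl–divalent palladium species binds the vinyl group and induces a 1,2-shift of the aryl group from boron to the α-carbon while palladium bonds the β-carbon, after which reductive elimination forms the CH2–C2(benzofuran) bond. The closest known reaction type is the palladium-catalysed enantioselective conjunctive cross-coupling of vinylboron ate complexes with aryl and alkenyl triflates. No ring is closed. The one new stereocenter, the boron-bearing carbon (S), is set by the chiral bisphosphine on palladium, which selects the enantioface of the vinyl group in the metallate shift. The step needs the conjunctive pathway to outrun direct Suzuki–Miyaura transfer of vinyl or aryl from boron: halide-free aryllithium from ortho-metalation, the triflate leaving group and the bisphosphine keep palladium cationic and alkene-binding, and the electron-rich aryl group should migrate readily despite its two ortho substituents. Both ketones are masked as silyl enol ethers, so neither the aryllithium nor the ate complex meets a carbonyl group.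

Step 18
Reactants: 18 stannyl carbamate; 31 secondary benzylic boronate
Product: 35 (2RS,3S)-1,3-di-Ar-4-Bf-butan-2-ol, via lithiated carbamate 32 (not isolated), via borate complex 33 (not isolated), via homologated boronate 34 (not isolated)
Conditions: 18 (1.6 equiv), n-BuLi (1.5 equiv), Et2O, −78 °C; 31, −78 → 35 °C; then NaOH, H2O2, THF/H2O, 0 °C → rt
Reagents that add atoms: hydrogen peroxide, OO
Why: Tin–lithium exchange gives carbenoid 32, which adds to boron of 31, and the 1,2-metallate rearrangement with loss of carbamate (lithiation–borylation homologation) moves C3 from boron to carbon with retention before the new C–B bond is oxidized; the carbinol configuration is irrelevant because that carbon becomes the ketone.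

Step 19
Reactants: 35 secondary alcohol
Product: 36 (3S)-1,3-di-Ar-4-Bf-butan-2-one
Conditions: DMP, NaHCO3, CH2Cl2, 0 °C → rt
Reagents that add atoms: none
Why: Buffered Dess–Martin oxidation is neutral and should give the ketone without enolization at the adjacent aryl-bearing C3.

Step 20
Reactants: 36 ketone
Product: 38 (2R,3S)-4,4′-bis(benzyloxy)-3-{[4,6-bis(benzyloxy)-5-(3-methylbutanoyl)benzofuran-2-yl]methyl}-6,6′-dihydroxy-7,7′-bis(3-methylbutanoyl)-3H,3′H-2,2′-spirobi[benzofuran], via open triketone 37 (not isolated)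
Conditions: 3 M aq. HCl, MeOH/THF, 40 °C; then CSA (cat.), CH2Cl2, 4 Å MS, rt
Reagents that add atoms: none
Why: Acid hydrolysis of the four MOM acetals and three silyl enol ethers gives 37, in which on each of rings A and B the only free hydroxyl ortho to the side chain adds to the ketone (acid-catalysed spiroketalization, two 5-exo closures through hemiketal and oxocarbenium ion) while the benzyl ethers block the alternative phenols and the neighbouring freed hydroxyls take over the hydrogen bond to each acyl group; the spiro centre is set under equilibrating conditions, which should favour the isomer with the C3 side chain anti to the ring A methylene, as in the target.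

Step 21
Reactants: 38 tetra-O-benzyl spiroketal
Product: 39 CNP0169640.1, (2R,3S)-3-{[4,6-dihydroxy-5-(3-methylbutanoyl)benzofuran-2-yl]methyl}-4,4′,6,6′-tetrahydroxy-7,7′-bis(3-methylbutanoyl)-3H,3′H-2,2′-spirobi[benzofuran]
Conditions: H2 (1 atm), Pd on carbon (10% Pd/C), EtOAc/MeOH, rt
Reagents that add atoms: none
Why: Hydrogenolysis of the four benzyl ethers under neutral conditions should leave the chelated aryl ketones, benzofuran ring C and the bis-aryl ketal (no benzylic C–O bond) untouched.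

Compound list
1 | phloroglucinol | Oc1cc(O)cc(O)c1 | starting material
2 | isovaleryl chloride | CC(C)CC(Cl)=O | starting material
3 | 1-(2,4,6-trihydroxyphenyl)-3-methylbutan-1-one | CC(C)CC(=O)c1c(O)cc(O)cc1O | intermediate
4 | benzyl bromide | BrCc1ccccc1 | starting material
5 | 1-[4-(benzyloxy)-2,6-dihydroxyphenyl]-3-methylbutan-1-one | CC(C)CC(=O)c1c(O)cc(OCc2ccccc2)cc1O | intermediate
6 | chloromethyl methyl ether | COCCl | starting material
7 | 1-[4-(benzyloxy)-2,6-bis(methoxymethoxy)phenyl]-3-methylbutan-1-one | CC(C)CC(=O)c1c(OCOC)cc(OCc2ccccc2)cc1OCOC | intermediate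
8 | potassium (Z)-enolate of 7 | CC(C)/C=C(\[O-])c1c(OCOC)cc(OCc2ccccc2)cc1OCOC.[K+] | intermediate
9 | {[(Z)-1-[4-(benzyloxy)-2,6-bis(methoxymethoxy)phenyl]-3-methylbut-1-enyl]oxy}triisopropylsilane (common arene) | CC(C)/C=C(\O[Si](C(C)C)(C(C)C)C(C)C)c1c(OCOC)cc(OCc2ccccc2)cc1OCOC | intermediate
10 | 1-[4-(benzyloxy)-3-iodo-2,6-bis(methoxymethoxy)phenyl]-3-methylbutan-1-one | CC(C)CC(=O)c1c(OCOC)c(I)c(OCc2ccccc2)cc1OCOC | intermediate
11 | potassium (Z)-enolate of 10 | CC(C)/C=C(\[O-])c1c(OCOC)c(I)c(OCc2ccccc2)cc1OCOC.[K+] | intermediate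
12 | Ar iodide, {[(Z)-1-[4-(benzyloxy)-3-iodo-2,6-bis(methoxymethoxy)phenyl]-3-methylbut-1-enyl]oxy}triisopropylsilane | Ic1c(OCOC)c(/C(O[Si](C(C)C)(C(C)C)C(C)C)=C/C(C)C)c(OCOC)cc1OCc1ccccc1 | intermediate
13 | ethylene oxide | C1CO1 | starting material
14 | Ar–MgCl, ring A arylmagnesium chloride (as its LiCl complex) | Cl[Mg]c1c(OCOC)c(/C(O[Si](C(C)C)(C(C)C)C(C)C)=C/C(C)C)c(OCOC)cc1OCc1ccccc1 | intermediate
15 | 2-Ar-ethanol | OCCc1c(OCOC)c(/C(O[Si](C(C)C)(C(C)C)C(C)C)=C/C(C)C)c(OCOC)cc1OCc1ccccc1 | intermediate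
16 | 2-Ar-acetaldehyde | O=CCc1c(OCOC)c(/C(O[Si](C(C)C)(C(C)C)C(C)C)=C/C(C)C)c(OCOC)cc1OCc1ccccc1 | intermediate
17 | lithium 2-Ar-1-(tributylstannyl)ethoxide (racemic) | CCCC[Sn](CCCC)(CCCC)C(O[Li])Cc1c(OCOC)c(/C(O[Si](C(C)C)(C(C)C)C(C)C)=C/C(C)C)c(OCOC)cc1OCc1ccccc1 | intermediate
18 | 2-Ar-1-(tributylstannyl)ethyl N,N-diisopropylcarbamate (racemic) | CCCC[Sn](CCCC)(CCCC)C(OC(=O)N(C(C)C)C(C)C)Cc1c(OCOC)c(/C(O[Si](C(C)C)(C(C)C)C(C)C)=C/C(C)C)c(OCOC)cc1OCc1ccccc1 | intermediate
19 | allyl bromide | C=CCBr | starting material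
20 | 1-[4-(allyloxy)-2,6-dihydroxyphenyl]-3-methylbutan-1-one | CC(C)CC(=O)c1c(O)cc(OCC=C)cc1O | intermediate
21 | 1-[4-(allyloxy)-2,6-bis(benzyloxy)phenyl]-3-methylbutan-1-one | CC(C)CC(=O)c1c(OCc2ccccc2)cc(OCC=C)cc1OCc1ccccc1 | intermediate
22 | 1-[3-allyl-2,6-bis(benzyloxy)-4-hydroxyphenyl]-3-methylbutan-1-one | CC(C)CC(=O)c1c(OCc2ccccc2)c(CC=C)c(O)cc1OCc1ccccc1 | intermediate
23 | 2-[2,4-bis(benzyloxy)-6-hydroxy-3-(3-methylbutanoyl)phenyl]acetaldehyde | CC(C)CC(=O)c1c(OCc2ccccc2)c(CC=O)c(O)cc1OCc1ccccc1 | intermediate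
24 | 1-[4,6-bis(benzyloxy)-2-hydroxy-2,3-dihydrobenzofuran-5-yl]-3-methylbutan-1-one (racemic lactol) | CC(C)CC(=O)c1c(OCc2ccccc2)cc2OC(O)Cc2c1OCc1ccccc1 | intermediate
25 | 4,6-bis(benzyloxy)-5-(3-methylbutanoyl)benzofuran-2(3H)-one | CC(C)CC(=O)c1c(OCc2ccccc2)cc2OC(=O)Cc2c1OCc1ccccc1 | intermediate
26 | 4,6-bis(benzyloxy)-5-(3-methylbutanoyl)benzofuran-2-yl trifluoromethanesulfonate | O=S(=O)(Oc1cc2c(OCc3ccccc3)c(C(=O)CC(C)C)c(OCc3ccccc3)cc2o1)C(F)(F)F | intermediate
27 | Bf trifluoromethanesulfonate, ring C benzofuran-2-yl triflate | O=S(=O)(Oc1cc2c(OCc3ccccc3)c(/C(O[Si](C(C)C)(C(C)C)C(C)C)=C/C(C)C)c(OCc3ccccc3)cc2o1)C(F)(F)F | intermediate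
28 | vinylboronic acid pinacol ester | C=CB1OC(C)(C)C(C)(C)O1 | starting material
29 | Ar–Li, ring B aryllithium | [Li]c1c(OCOC)c(/C(O[Si](C(C)C)(C(C)C)C(C)C)=C/C(C)C)c(OCOC)cc1OCc1ccccc1 | intermediate
30 | lithium Ar(vinyl)(pinacolato)borate, ate complex | [Li+].C=C[B-]1(OC(C)(C)C(C)(C)O1)c1c(OCOC)c(/C(O[Si](C(C)C)(C(C)C)C(C)C)=C/C(C)C)c(OCOC)cc1OCc1ccccc1 | intermediate
31 | 2-[(1S)-1-Ar-2-Bf-ethyl]-4,4,5,5-tetramethyl-1,3,2-dioxaborolane | COCOc1c(/C(O[Si](C(C)C)(C(C)C)C(C)C)=C/C(C)C)c(OCOC)cc(OCc2ccccc2)c1[C@@H](B1OC(C)(C)C(C)(C)O1)Cc1cc2c(OCc3ccccc3)c(/C(O[Si](C(C)C)(C(C)C)C(C)C)=C/C(C)C)c(OCc3ccccc3)cc2o1 | intermediate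
32 | 2-Ar-1-lithioethyl N,N-diisopropylcarbamate (racemic) | [Li]C(OC(=O)N(C(C)C)C(C)C)Cc1c(OCOC)c(/C(O[Si](C(C)C)(C(C)C)C(C)C)=C/C(C)C)c(OCOC)cc1OCc1ccccc1 | intermediate
33 | lithium borate complex of 31 and 32 (C3 configuration of 31 retained, epimers at the carbamate carbon) | [Li+].COCOc1c(/C(O[Si](C(C)C)(C(C)C)C(C)C)=C/C(C)C)c(OCOC)cc(OCc2ccccc2)c1[C@@H]([B-]1(OC(C)(C)C(C)(C)O1)C(OC(=O)N(C(C)C)C(C)C)Cc1c(OCOC)c(/C(O[Si](C(C)C)(C(C)C)C(C)C)=C/C(C)C)c(OCOC)cc1OCc1ccccc1)Cc1cc2c(OCc3ccccc3)c(/C(O[Si](C(C)C)(C(C)C)C(C)C)=C/C(C)C)c(OCc3ccccc3)cc2o1 | intermediate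
34 | 2-[(2RS,3R)-1,3-di-Ar-4-Bf-butan-2-yl]-4,4,5,5-tetramethyl-1,3,2-dioxaborolane (same spatial arrangement at C3 as in 31) | COCOc1c(/C(O[Si](C(C)C)(C(C)C)C(C)C)=C/C(C)C)c(OCOC)cc(OCc2ccccc2)c1[C@@H](C(B1OC(C)(C)C(C)(C)O1)Cc1c(OCOC)c(/C(O[Si](C(C)C)(C(C)C)C(C)C)=C/C(C)C)c(OCOC)cc1OCc1ccccc1)Cc1cc2c(OCc3ccccc3)c(/C(O[Si](C(C)C)(C(C)C)C(C)C)=C/C(C)C)c(OCc3ccccc3)cc2o1 | intermediate
35 | (2RS,3S)-1,3-di-Ar-4-Bf-butan-2-ol | COCOc1c(/C(O[Si](C(C)C)(C(C)C)C(C)C)=C/C(C)C)c(OCOC)cc(OCc2ccccc2)c1[C@@H](C(O)Cc1c(OCOC)c(/C(O[Si](C(C)C)(C(C)C)C(C)C)=C/C(C)C)c(OCOC)cc1OCc1ccccc1)Cc1cc2c(OCc3ccccc3)c(/C(O[Si](C(C)C)(C(C)C)C(C)C)=C/C(C)C)c(OCc3ccccc3)cc2o1 | intermediate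
36 | (3S)-1,3-di-Ar-4-Bf-butan-2-one | COCOc1c(/C(O[Si](C(C)C)(C(C)C)C(C)C)=C/C(C)C)c(OCOC)cc(OCc2ccccc2)c1[C@@H](C(=O)Cc1c(OCOC)c(/C(O[Si](C(C)C)(C(C)C)C(C)C)=C/C(C)C)c(OCOC)cc1OCc1ccccc1)Cc1cc2c(OCc3ccccc3)c(/C(O[Si](C(C)C)(C(C)C)C(C)C)=C/C(C)C)c(OCc3ccccc3)cc2o1 | intermediate
37 | (3S)-1,3-bis[6-(benzyloxy)-2,4-dihydroxy-3-(3-methylbutanoyl)phenyl]-4-[4,6-bis(benzyloxy)-5-(3-methylbutanoyl)benzofuran-2-yl]butan-2-one | Oc1c(C(=O)CC(C)C)c(O)cc(OCc2ccccc2)c1[C@@H](C(=O)Cc1c(O)c(C(=O)CC(C)C)c(O)cc1OCc1ccccc1)Cc1cc2c(OCc3ccccc3)c(C(=O)CC(C)C)c(OCc3ccccc3)cc2o1 | intermediate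
38 | (2R,3S)-4,4′-bis(benzyloxy)-3-{[4,6-bis(benzyloxy)-5-(3-methylbutanoyl)benzofuran-2-yl]methyl}-6,6′-dihydroxy-7,7′-bis(3-methylbutanoyl)-3H,3′H-2,2′-spirobi[benzofuran] (C3 side chain cis to the ring A oxygen) | CC(C)CC(=O)c1c(O)cc(OCc3ccccc3)c2c1O[C@]1(C2)Oc2c(C(=O)CC(C)C)c(O)cc(OCc3ccccc3)c2[C@@H]1Cc1cc2c(OCc3ccccc3)c(C(=O)CC(C)C)c(OCc3ccccc3)cc2o1 | intermediate
39 | CNP0169640.1, (2R,3S)-3-{[4,6-dihydroxy-5-(3-methylbutanoyl)benzofuran-2-yl]methyl}-4,4′,6,6′-tetrahydroxy-7,7′-bis(3-methylbutanoyl)-3H,3′H-2,2′-spirobi[benzofuran] | CC(C)CC(=O)c1c(O)cc(O)c2c1O[C@]1(C2)Oc2c(C(=O)CC(C)C)c(O)cc(O)c2[C@@H]1Cc1cc2c(O)c(C(=O)CC(C)C)c(O)cc2o1 | target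

Total step count: 21. Longest linear sequence: 13 steps (steps 1, 10–21).

Steps most likely to fail

1. Step 17. The hindered, di-ortho-substituted aryl group may shift too slowly, so that vinyl or aryl is transferred directly from boron to palladium, or the enantioface selection may be eroded. Fallback by enantioselective lithiation–borylation, setting out from arene 9 and triflate 27 and returning at 31: arene 9 is ortho-lithiated with n-BuLi and quenched with 2-isopropoxy-4,4,5,5-tetramethyl-1,3,2-dioxaborolane to give the aryl pinacol boronate F1. Triflate 27 is vinylated with 28 (Pd(PPh3)4, K3PO4) to the 2-vinylbenzofuran F2, hydroborated and oxidized (9-BBN; NaBO3·4H2O) to the alcohol F3 and carbamoylated (iPr2NC(O)Cl, NaH) to the carbamate F4. Deprotonation with s-BuLi/(+)-sparteine in Et2O at −78 °C should give the R-configured lithiated carbamate F5 (the sparteine antipode is chosen for this sense). F5 is borylated by F1 with retention, and the 1,2-shift of the aryl group with inversion at carbon delivers 31.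

2. Step 20. A hemiketal may dehydrate to a benzofuran (on the ring A side, or on the ring B side with loss of the C3 stereocentre), C3 may epimerize through the enol, or the ring B phenol may add to protonated benzofuran ring C. Fallback by closing the ketal before the acyl groups are unmasked, setting out from 36 and returning at 38: the MOM groups alone are removed with TMSOTf/2,2′-bipyridyl in CH2Cl2 and then water, giving the tetraphenol tris(silyl enol ether) F6. Its phenols are electron-rich and not hydrogen-bonded, so catalytic CSA in CH2Cl2 over 4 Å MS should close the spiroketal tris(silyl enol ether) F7 under mild acid. HF·pyridine then releases the three ketones to give 38.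

3. Step 18. The crowded borate complex may revert to its components or fail to rearrange, and one antipode of the racemic carbenoid may react sluggishly. Fallback by acylation and α-arylation, setting out from 31 and the aryl iodide 12 and returning at 36: Zweifel coupling of 31 with 1-ethoxyvinyllithium (I2, MeOH; NaOMe) gives the ethyl enol ether F8 with retention. Oxalic acid in wet THF hydrolyses it to the methyl ketone F9, and LiN(iPr)2/Me3SiCl at −78 °C gives the terminal trimethylsilyl enol ether F10. Palladium-catalysed α-arylation (Pd2(dba)3, P(t-Bu)3, Bu3SnF) with the aryl iodide 12 then gives 36.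

Further compounds
F1 | step 17 | 2-Ar-4,4,5,5-tetramethyl-1,3,2-dioxaborolane | CC1(C)OB(OC1(C)C)c1c(OCOC)c(/C(O[Si](C(C)C)(C(C)C)C(C)C)=C/C(C)C)c(OCOC)cc1OCc1ccccc1
F2 | step 17 | Bf-ethene (2-vinylbenzofuran) | C=Cc1cc2c(OCc3ccccc3)c(/C(O[Si](C(C)C)(C(C)C)C(C)C)=C/C(C)C)c(OCc3ccccc3)cc2o1
F3 | step 17 | 2-Bf-ethanol | OCCc1cc2c(OCc3ccccc3)c(/C(O[Si](C(C)C)(C(C)C)C(C)C)=C/C(C)C)c(OCc3ccccc3)cc2o1
F4 | step 17 | 2-Bf-ethyl N,N-diisopropylcarbamate | CC(C)N(C(C)C)C(=O)OCCc1cc2c(OCc3ccccc3)c(/C(O[Si](C(C)C)(C(C)C)C(C)C)=C/C(C)C)c(OCc3ccccc3)cc2o1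
F5 | step 17 | (1R)-2-Bf-1-lithioethyl N,N-diisopropylcarbamate | CC(C)N(C(C)C)C(=O)O[C@H]([Li])Cc1cc2c(OCc3ccccc3)c(/C(O[Si](C(C)C)(C(C)C)C(C)C)=C/C(C)C)c(OCc3ccccc3)cc2o1
F6 | step 20 | (3S)-1,3-bis{6-(benzyloxy)-2,4-dihydroxy-3-[(Z)-3-methyl-1-(triisopropylsilyloxy)but-1-enyl]phenyl}-4-Bf-butan-2-one | Oc1c(/C(O[Si](C(C)C)(C(C)C)C(C)C)=C/C(C)C)c(O)cc(OCc2ccccc2)c1[C@@H](C(=O)Cc1c(O)c(/C(O[Si](C(C)C)(C(C)C)C(C)C)=C/C(C)C)c(O)cc1OCc1ccccc1)Cc1cc2c(OCc3ccccc3)c(/C(O[Si](C(C)C)(C(C)C)C(C)C)=C/C(C)C)c(OCc3ccccc3)cc2o1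
F7 | step 20 | tris(triisopropylsilyl enol ether) of 38 | CC(C)/C=C(\O[Si](C(C)C)(C(C)C)C(C)C)c1c(O)cc(OCc3ccccc3)c2c1O[C@]1(C2)Oc2c(/C(O[Si](C(C)C)(C(C)C)C(C)C)=C/C(C)C)c(O)cc(OCc3ccccc3)c2[C@@H]1Cc1cc2c(OCc3ccccc3)c(/C(O[Si](C(C)C)(C(C)C)C(C)C)=C/C(C)C)c(OCc3ccccc3)cc2o1
F8 | step 18 | (3S)-3-Ar-4-Bf-2-ethoxybut-1-ene | COCOc1c(/C(O[Si](C(C)C)(C(C)C)C(C)C)=C/C(C)C)c(OCOC)cc(OCc2ccccc2)c1[C@@H](C(=C)OCC)Cc1cc2c(OCc3ccccc3)c(/C(O[Si](C(C)C)(C(C)C)C(C)C)=C/C(C)C)c(OCc3ccccc3)cc2o1
F9 | step 18 | (3S)-3-Ar-4-Bf-butan-2-one | COCOc1c(/C(O[Si](C(C)C)(C(C)C)C(C)C)=C/C(C)C)c(OCOC)cc(OCc2ccccc2)c1[C@@H](C(C)=O)Cc1cc2c(OCc3ccccc3)c(/C(O[Si](C(C)C)(C(C)C)C(C)C)=C/C(C)C)c(OCc3ccccc3)cc2o1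
F10 | step 18 | (3S)-3-Ar-4-Bf-2-(trimethylsilyloxy)but-1-ene | COCOc1c(/C(O[Si](C(C)C)(C(C)C)C(C)C)=C/C(C)C)c(OCOC)cc(OCc2ccccc2)c1[C@@H](C(=C)O[Si](C)(C)C)Cc1cc2c(OCc3ccccc3)c(/C(O[Si](C(C)C)(C(C)C)C(C)C)=C/C(C)C)c(OCc3ccccc3)cc2o1
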